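The time of reading was where I began, and for midnight I set it aside: Friday's left-handed product read 9.5% at 12.0 min and 9.7% at 20.0 min, and Tuesday's 11.8% and 11.9%, so I took 25 min to lie on the plateau. You expected midnight's 2.5 mol% of free catalyst to beat dusk's 1.2 mol%. I doubted it. Tuesday's loading was 1.83 times Friday's and raised the plateau by 2.2 percentage points, whereas Thursday's 1.6 equiv of partner, with 2.5 mol% of free catalyst, reached 22.4%.

the same everywhere: left-handed substrate 0.20 M; right-handed substrate 0.20 M

| run | partner | protic impurity | free catalyst | remark | time |
|---|---|---|---|---|---|
| Friday's | 1 equiv (fed, over 1.5 min) | 0.10 M | 1.8 mol% | run made earlier; the fed solution adds 1.0 times the starting volume |  |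
| Tuesday's | 1 equiv (fed, over 1.5 min) | 0.10 M | 3.3 mol% | run made earlier; the fed solution adds 1.0 times the starting volume |  |
| Thursday's | 1.6 equiv (fed, over 1.5 min) | 0.10 M | 2.5 mol% | run made earlier; the fed solution adds 1.0 times the starting volume |  |
| dusk | 3.00 equiv | 0.100 M | 1.2 mol% | everything together at the start, the whole solution of partner included, so that from the start the volume is larger by 1.0 times the starting volume | 25 min |
| midnight | 1.00 equiv (fed, over 1.5 min) | 0.100 M | 2.5 mol% | the fed solution adds 1.0 times the starting volume | 25 min |

| run | time / min | left-handed product / % | left-handed substrate / % |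
|---|---|---|---|
| Friday's | 2.00 | 3.6 | 46.6 |
| Friday's | 6.00 | 7.9 | 42.4 |
| Friday's | 12.0 | 9.5 | 40.3 |
| Friday's | 20.0 | 9.7 | 40.2 |
| Tuesday's | 2.00 | 5.5 | 44.7 |
| Tuesday's | 6.00 | 10.9 | 39.9 |
| Tuesday's | 12.0 | 11.8 | 38.7 |
| Tuesday's | 20.0 | 11.9 | 38.5 |
| Thursday's | 2.00 | 7.0 | 42.5 |
| Thursday's | 6.00 | 17.4 | 32.4 |
| Thursday's | 12.0 | 21.8 | 28.3 |
| Thursday's | 20.0 | 22.4 | 27.6 |

(standard deviation of a reading: 0.3 percentage points)

- which of the two ends with the higher amount of left-handed product, in percent of the left-handed substrate and right-handed substrate together charged ("neither" if they lie within 2 percentage points) (dusk / midnight / neither)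
- left-handed product at the end, in percent of the left-handed substrate and right-handed substrate together charged, dusk
- left-handed product at the end, in percent of the left-handed substrate and right-handed substrate together charged, midnight

- free catalyst is single-handed; left-handed substrate and right-handed substrate are mirror images of each other, charged as a racemate, each of them at the stated concentration
- every charge counts on the volume at the start, and the solution that is fed holds the whole dose

So I reckoned the partner demand: the partner a flask can take up, in equivalents of left-handed substrate, assuming one partner for each molecule of either substrate or of protic impurity. Friday's left-handed product and substrate together read 49.9% at 20.0 min, against the 50.0% charged as left-handed substrate; that balance speaks of the substrate, so the count of partner stayed my assumption.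

demand = (left-handed substrate + right-handed substrate + protic impurity) / left-handed substrate = 2.50 equiv

midnight: charged / demand = 40.0%

dusk: charged / demand = 120%

The demand is the crossing. Midnight's 1.00 equiv is less than the demand, so partner is its limiting reagent, and between Friday's and Tuesday's loadings I read 10.7%. Dusk's 3.00 equiv is more than the demand, so dusk heads for the ceiling of 50.0%; how near it came by 25 min I left open.

The forecast named dusk, with 43% (38% to 47%) for dusk and 10.8% (10.1% to 11.5%) for midnight, and reasoned “Dusk has excess partner, so it is time-limited”.

Dusk ended at 49.3% and midnight at 10.8%, so dusk stood higher by 38 points. At 25.0 min dusk held 17% of its partner, with 1.4% of its left-handed substrate left. The demand reckons the partner's remainder from the charges: taking the whole 2.50 equiv from dusk's 3.00 equiv leaves 16.7%.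

    partner + catalyst intermediate A → free catalyst + left-handed product (k = 25.0 M⁻¹ s⁻¹)
    free catalyst + left-handed substrate ⇌ catalyst intermediate A (K = 2.00 M⁻¹, k = 130 M⁻¹ s⁻¹)
    free catalyst + right-handed substrate ⇌ catalyst intermediate B (K = 71.0 M⁻¹, k = 150 M⁻¹ s⁻¹)
    partner + protic impurity → quenched reagent (k = 0.150 M⁻¹ s⁻¹)
    partner + catalyst intermediate B → free catalyst + right-handed product (k = 1.30 M⁻¹ s⁻¹)

Midnight's recipe with 4.00 equiv of partner also stands above the demand, and the demand gives a remainder of 37.5% there. That flask ended with 38% of its partner and 50.0% left-handed product.

All runs were generated by integration for substances that don't exist, noise included.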